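The 2,2-dimethyl-2H-pyran fused to ring B is disconnected back to a 1,1-dimethylpropargyl ether on O4'. The key step exploits the fact that O4' is flanked by only one unsubstituted carbon, C3' (C5' bears oxygen), so a thermal [3,3] shift, hydrogen shift and oxa-6π closure can annulate the pyran only across C3'–C4'. One neutral heating step thereby forms the C3'–C4'' bond, re-forms the O–C2'' bond and closes the last ring. Its precursor is the complete flavonol carrying the 8-(1,1-dimethylallyl) and 2'-prenyl groups, a free chelated 3-OH, methoxymethyl ethers on O5, O7 and O5', and the propargyl ether on O4', assembled from two fragments by chalcone formation and oxidative cyclisation.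

Key step: step 11

Remark: the target has no stereogenic element, so no stereocontrol is needed; 2-bromo-4,5-dihydroxybenzaldehyde (whose two hydroxyls can be told apart) and tributyl(3-methylbut-2-en-1-yl)stannane are taken as catalogue compounds.

Step 1
Reactants: 1 2',4',6'-trihydroxyacetophenone; 2 prenyl bromide
Product: 3 1-[2,6-dihydroxy-4-(3-methylbut-2-en-1-yloxy)phenyl]ethanone
Conditions: K2CO3 (1.1 equiv), acetone, rt → 50 °C
Reagents that add atoms: prenyl bromide (2), CC(C)=CCBr
Why: Williamson ether synthesis; with one equivalent of weak base only the 4-OH, the most acidic hydroxyl and the only one not hydrogen-bonded to the acetyl carbonyl, is deprotonated and alkylated at oxygen.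

Step 2
Reactants: 3 1-[2,6-dihydroxy-4-(3-methylbut-2-en-1-yloxy)phenyl]ethanone
Product: 5 1-[2,4,6-trihydroxy-3-(2-methylbut-3-en-2-yl)phenyl]ethanone, via ortho-dienone 4 (not isolated)
Conditions: PhNEt2, 185 °C, Ar
Reagents that add atoms: none
Why: Aromatic Claisen rearrangement; the [3,3] shift can reach only C3 or C5, which are identical by symmetry, while the para carbon carries the acetyl group, so tautomerisation of dienone 4 should give a single ortho-(1,1-dimethylallyl)phenol with the allyl unit inverted as required.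

Step 3
Reactants: 5 1-[2,4,6-trihydroxy-3-(2-methylbut-3-en-2-yl)phenyl]ethanone
Product: 6 1-[2-hydroxy-4,6-bis(methoxymethoxy)-3-(2-methylbut-3-en-2-yl)phenyl]ethanone
Conditions: MOMCl (2.2 equiv), K2CO3, acetone, 0 °C → rt
Reagents that add atoms: chloromethyl methyl ether, COCCl
Why: MOM protection (O-alkylation with an α-chloro ether) should cap the free 4-OH and, of the two carbonyl-bonded hydroxyls, the unhindered 6-OH, whereas the 2-OH is shielded by the neighbouring quaternary carbon and held in the chelate, so it stays free for the later pyranone closure next to C3.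

Step 4
Reactants: 7 2-bromo-4,5-dihydroxybenzaldehyde
Product: 8 2-bromo-5-hydroxy-4-[(4-methoxybenzyl)oxy]benzaldehyde
Conditions: PMBCl (1.05 equiv), NaHCO3, NaI (cat.), DMF, 40 °C
Reagents that add atoms: 4-methoxybenzyl chloride, COc1ccc(CCl)cc1
Why: Williamson ether synthesis under weak base is selective for the 4-OH, which is para to the formyl group and therefore the more acidic phenol, the established pattern for mono-alkylation of 3,4-dihydroxybenzaldehydes.

Step 5
Reactants: 8 2-bromo-5-hydroxy-4-[(4-methoxybenzyl)oxy]benzaldehyde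
Product: 9 2-bromo-4-[(4-methoxybenzyl)oxy]-5-(methoxymethoxy)benzaldehyde
Conditions: MOMCl, K2CO3, acetone, rt
Reagents that add atoms: chloromethyl methyl ether, COCCl
Why: MOM protection of the remaining phenol (Williamson-type alkylation) proceeds under mild base without touching the aldehyde, the bromide or the PMB ether.

Step 6
Reactants: 9 2-bromo-4-[(4-methoxybenzyl)oxy]-5-(methoxymethoxy)benzaldehyde; 10 tributyl(3-methylbut-2-en-1-yl)stannane
Product: 11 4-[(4-methoxybenzyl)oxy]-5-(methoxymethoxy)-2-(3-methylbut-2-en-1-yl)benzaldehyde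
Conditions: Pd(PPh3)4 (5 mol%), DMF, 90 °C, Ar
Reagents that add atoms: tributyl(3-methylbut-2-en-1-yl)stannane (10), CCCC[Sn](CCCC)(CCCC)CC=C(C)C
Why: Stille cross-coupling; oxidative addition into the C–Br bond is assisted by the ortho-formyl group, and reductive elimination from the aryl(allyl)palladium species at the less substituted allyl terminus should give the linear prenyl arene under neutral conditions that the acetal and benzyl ethers tolerate.

Step 7
Reactants: 11 4-[(4-methoxybenzyl)oxy]-5-(methoxymethoxy)-2-(3-methylbut-2-en-1-yl)benzaldehyde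
Product: 12 4-hydroxy-5-(methoxymethoxy)-2-(3-methylbut-2-en-1-yl)benzaldehyde
Conditions: DDQ, CH2Cl2/pH 7 buffer, 0 °C → rt
Reagents that add atoms: none
Why: Oxidative cleavage of the 4-methoxybenzyl ether by DDQ (hydride abstraction at the electron-rich benzylic carbon, then hydrolysis) should free O4 selectively, since the MOM ether and the formyl-deactivated prenyl arene are poor hydride donors.

Step 8
Reactants: 12 4-hydroxy-5-(methoxymethoxy)-2-(3-methylbut-2-en-1-yl)benzaldehyde; 13 3-chloro-3-methylbut-1-yne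
Product: 14 5-(methoxymethoxy)-4-[(2-methylbut-3-yn-2-yl)oxy]-2-(3-methylbut-2-en-1-yl)benzaldehyde
Conditions: CuCl2·2H2O (1 mol%), DBU, MeCN, 0 °C
Reagents that add atoms: 3-chloro-3-methylbut-1-yne (13), CC(C)(Cl)C#C
Why: Copper-catalysed O-propargylation of a phenol with a tertiary propargylic chloride works best for acidic phenols such as this para-formyl phenol and runs at 0 °C, far below the temperature at which the new ether rearranges.

Step 9
Reactants: 6 1-[2-hydroxy-4,6-bis(methoxymethoxy)-3-(2-methylbut-3-en-2-yl)phenyl]ethanone; 14 5-(methoxymethoxy)-4-[(2-methylbut-3-yn-2-yl)oxy]-2-(3-methylbut-2-en-1-yl)benzaldehyde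
Product: 16 (E)-1-[2-hydroxy-4,6-bis(methoxymethoxy)-3-(2-methylbut-3-en-2-yl)phenyl]-3-[5-(methoxymethoxy)-4-(2-methylbut-3-yn-2-yloxy)-2-(3-methylbut-2-en-1-yl)phenyl]prop-2-en-1-one, via aldol adduct 15 (not isolated)
Conditions: KOH, EtOH/H2O, rt
Reagents that add atoms: none
Why: Claisen–Schmidt condensation; the methyl ketone enolate adds to the non-enolisable aldehyde and aldol 15 loses water (E1cB) to the conjugated (E)-enone, the acetals, the alkenes and the terminal alkyne being stable to hydroxide.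

Step 10
Reactants: 16 (E)-chalcone from step 9
Product: 18 3-hydroxy-5,7-bis(methoxymethoxy)-8-(2-methylbut-3-en-2-yl)-2-[5-(methoxymethoxy)-4-(2-methylbut-3-yn-2-yloxy)-2-(3-methylbut-2-en-1-yl)phenyl]-4H-chromen-4-one, via trans-dihydroflavonol 17 (not isolated)
Conditions: 30% H2O2, NaOH, MeOH, 0 °C → rt
Reagents that add atoms: hydrogen peroxide, OO
Why: Algar–Flynn–Oyamada reaction; alkaline hydrogen peroxide should convert the 2'-hydroxychalcone, by phenoxide attack at the β-carbon and oxygenation at the α-carbon, into dihydroflavonol 17 and oxidise it on to the flavonol, while the isolated alkenes and the alkyne do not react with hydroperoxide anion and the only free phenol lies next to the 1,1-dimethylallyl carbon, which places that group at C8.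

Step 11
Reactants: 18 4'-O-(1,1-dimethylpropargyl) flavonol from step 10
Product: 22 3-hydroxy-5,7-bis(methoxymethoxy)-2-[8-(methoxymethoxy)-2,2-dimethyl-5-(3-methylbut-2-en-1-yl)-2H-chromen-6-yl]-8-(2-methylbut-3-en-2-yl)-4H-chromen-4-one, via allenyl dienone 19 (not isolated), via allenyl phenol 20 (not isolated), via ortho-quinone methide 21 (not isolated)
Conditions: degassed o-xylene, 140 °C, Ar
Reagents that add atoms: none
Why: Heating should trigger the aryl propargyl ether Claisen rearrangement: a [3,3] shift joins C3' to the alkyne terminus to give allenyl dienone 19, which enolises to phenol 20, a 1,5-hydrogen shift from O4'–H to the central allene carbon gives ortho-quinone methide 21, and oxa-6π electrocyclisation re-forms the O–C(CH3)2 bond. The closest known reaction type is the thermal conversion of aryl 1,1-dimethylpropargyl ethers into 2,2-dimethyl-2H-chromenes. The single new ring, the pyran, closes by a thermal disrotatory six-electron electrocyclisation of the oxa-triene unit of 21, a six-membered closure that restores the aromaticity of ring B. No stereocentre is formed, so no stereocontrol is required. The step needs ortho regioselectivity, which the substrate fixes: of the two carbons flanking O4', C5' carries the methoxymethoxy group and a shift there gives a blocked dienone that can only revert, so only C3'–H leads on. The neutral medium should leave the prenyl, 1,1-dimethylallyl, acetal and chelated 3-OH groups untouched.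

Step 12
Reactants: 22 tris(methoxymethyl) ether of the target from step 11
Product: 23 broussoflavonol D
Conditions: AcCl (0.5 equiv) in MeOH (anhydrous HCl), 0 °C → rt
Reagents that add atoms: none
Why: Acid-catalysed transacetalisation with methanol (MOM ether cleavage) should release O5, O7 and O5' as phenols and dimethoxymethane, and dilute anhydrous acid at or below room temperature is chosen because aryl MOM ethers exchange faster than the chromene, prenyl or 1,1-dimethylallyl alkenes are protonated.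

Compound list
1 | 2',4',6'-trihydroxyacetophenone | CC(=O)c1c(O)cc(O)cc1O | starting material
2 | prenyl bromide (1-bromo-3-methylbut-2-ene) | CC(C)=CCBr | starting material
3 | 1-[2,6-dihydroxy-4-(3-methylbut-2-en-1-yloxy)phenyl]ethanone | CC(=O)c1c(O)cc(OCC=C(C)C)cc1O | intermediate
4 | 4-acetyl-3,5-dihydroxy-6-(2-methylbut-3-en-2-yl)cyclohexa-2,4-dien-1-one (racemic, not isolated) | CC(=O)C1=C(O)C(C(C)(C)C=C)C(=O)C=C1O | intermediate
5 | 1-[2,4,6-trihydroxy-3-(2-methylbut-3-en-2-yl)phenyl]ethanone | CC(=O)c1c(O)cc(O)c(C(C)(C)C=C)c1O | intermediate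
6 | 1-[2-hydroxy-4,6-bis(methoxymethoxy)-3-(2-methylbut-3-en-2-yl)phenyl]ethanone | CC(=O)c1c(OCOC)cc(OCOC)c(C(C)(C)C=C)c1O | intermediate
7 | 2-bromo-4,5-dihydroxybenzaldehyde | O=Cc1cc(O)c(O)cc1Br | starting material
8 | 2-bromo-5-hydroxy-4-[(4-methoxybenzyl)oxy]benzaldehyde | O=Cc1cc(O)c(OCc2ccc(OC)cc2)cc1Br | intermediate
9 | 2-bromo-4-[(4-methoxybenzyl)oxy]-5-(methoxymethoxy)benzaldehyde | O=Cc1cc(OCOC)c(OCc2ccc(OC)cc2)cc1Br | intermediate
10 | tributyl(3-methylbut-2-en-1-yl)stannane | CCCC[Sn](CCCC)(CCCC)CC=C(C)C | starting material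
11 | 4-[(4-methoxybenzyl)oxy]-5-(methoxymethoxy)-2-(3-methylbut-2-en-1-yl)benzaldehyde | O=Cc1cc(OCOC)c(OCc2ccc(OC)cc2)cc1CC=C(C)C | intermediate
12 | 4-hydroxy-5-(methoxymethoxy)-2-(3-methylbut-2-en-1-yl)benzaldehyde | O=Cc1cc(OCOC)c(O)cc1CC=C(C)C | intermediate
13 | 3-chloro-3-methylbut-1-yne | CC(C)(Cl)C#C | starting material
14 | 5-(methoxymethoxy)-4-[(2-methylbut-3-yn-2-yl)oxy]-2-(3-methylbut-2-en-1-yl)benzaldehyde | O=Cc1cc(OCOC)c(OC(C)(C)C#C)cc1CC=C(C)C | intermediate
15 | 3-hydroxy-1-[2-hydroxy-4,6-bis(methoxymethoxy)-3-(2-methylbut-3-en-2-yl)phenyl]-3-[5-(methoxymethoxy)-4-(2-methylbut-3-yn-2-yloxy)-2-(3-methylbut-2-en-1-yl)phenyl]propan-1-one (racemic, not isolated) | C=CC(C)(C)c1c(O)c(C(=O)CC(O)c2cc(OCOC)c(OC(C)(C)C#C)cc2CC=C(C)C)c(OCOC)cc1OCOC | intermediate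
16 | (E)-1-[2-hydroxy-4,6-bis(methoxymethoxy)-3-(2-methylbut-3-en-2-yl)phenyl]-3-[5-(methoxymethoxy)-4-(2-methylbut-3-yn-2-yloxy)-2-(3-methylbut-2-en-1-yl)phenyl]prop-2-en-1-one | C=CC(C)(C)c1c(O)c(C(=O)/C=C/c2cc(OCOC)c(OC(C)(C)C#C)cc2CC=C(C)C)c(OCOC)cc1OCOC | intermediate
17 | 2,3-trans-3-hydroxy-5,7-bis(methoxymethoxy)-8-(2-methylbut-3-en-2-yl)-2-[5-(methoxymethoxy)-4-(2-methylbut-3-yn-2-yloxy)-2-(3-methylbut-2-en-1-yl)phenyl]chroman-4-one (racemic, one enantiomer drawn, not isolated) | C=CC(C)(C)c1c(OCOC)cc(OCOC)c2c1O[C@@H](c1cc(OCOC)c(OC(C)(C)C#C)cc1CC=C(C)C)[C@H](O)C2=O | intermediate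
18 | 3-hydroxy-5,7-bis(methoxymethoxy)-8-(2-methylbut-3-en-2-yl)-2-[5-(methoxymethoxy)-4-(2-methylbut-3-yn-2-yloxy)-2-(3-methylbut-2-en-1-yl)phenyl]-4H-chromen-4-one (precursor of the key step) | C=CC(C)(C)c1c(OCOC)cc(OCOC)c2c(=O)c(O)c(-c3cc(OCOC)c(OC(C)(C)C#C)cc3CC=C(C)C)oc12 | intermediate
19 | flavonol 18 with ring B as 3-(methoxymethoxy)-5-(3-methylbuta-1,2-dienyl)-6-(3-methylbut-2-en-1-yl)-4-oxocyclohexa-2,6-dien-1-yl, C3' sp3 (racemic, not isolated) | C=CC(C)(C)c1c(OCOC)cc(OCOC)c2c(=O)c(O)c(C3=C(CC=C(C)C)C(C=C=C(C)C)C(=O)C(OCOC)=C3)oc12 | intermediate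
20 | 3-hydroxy-2-[4-hydroxy-5-(methoxymethoxy)-3-(3-methylbuta-1,2-dienyl)-2-(3-methylbut-2-en-1-yl)phenyl]-5,7-bis(methoxymethoxy)-8-(2-methylbut-3-en-2-yl)-4H-chromen-4-one (not isolated) | C=CC(C)(C)c1c(OCOC)cc(OCOC)c2c(=O)c(O)c(-c3cc(OCOC)c(O)c(C=C=C(C)C)c3CC=C(C)C)oc12 | intermediate
21 | ortho-quinone methide: flavonol with ring B as 4-oxo-3-(3-methylbut-2-enylidene)cyclohexa-1,5-diene bearing 5'-OMOM and 2'-prenyl (not isolated) | C=CC(C)(C)c1c(OCOC)cc(OCOC)c2c(=O)c(O)c(C3=C(CC=C(C)C)C(=CC=C(C)C)C(=O)C(OCOC)=C3)oc12 | intermediate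
22 | 3-hydroxy-5,7-bis(methoxymethoxy)-2-[8-(methoxymethoxy)-2,2-dimethyl-5-(3-methylbut-2-en-1-yl)-2H-chromen-6-yl]-8-(2-methylbut-3-en-2-yl)-4H-chromen-4-one (product of the key step) | C=CC(C)(C)c1c(OCOC)cc(OCOC)c2c(=O)c(O)c(-c3cc(OCOC)c4c(c3CC=C(C)C)C=CC(C)(C)O4)oc12 | intermediate
23 | broussoflavonol D, 3,5,7-trihydroxy-2-[8-hydroxy-2,2-dimethyl-5-(3-methylbut-2-en-1-yl)-2H-chromen-6-yl]-8-(2-methylbut-3-en-2-yl)-4H-chromen-4-one | C=CC(C)(C)c1c(O)cc(O)c2c(=O)c(O)c(-c3cc(O)c4c(c3CC=C(C)C)C=CC(C)(C)O4)oc12 | target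

Total step count: 12. Longest linear sequence: 9 steps (steps 4 to 12; the ring A branch, steps 1 to 3, joins at step 9).

Steps most likely to fail

Step 10. The phenoxide may close onto the α-carbon (five-membered closure leading to an aurone) instead of the β-carbon, a diversion favoured by the 6'-alkoxy group and the ortho-substituted B ring. The fallback builds the pyranone by aroyl transfer instead of chalcone oxidation; it sets out from ketone 6 and aldehyde 14 and returns to the route at flavonol 18. Ketone 6 would be deprotonated twice (NaHMDS, THF, −78 °C) and hydroxylated with 2-(phenylsulfonyl)-3-phenyloxaziridine to the α-hydroxy ketone F1. Aldehyde 14 would be oxidised (Pinnick oxidation: NaClO2, NaH2PO4, 2-methylbut-2-ene, t-BuOH/H2O) to the benzoic acid F2. Esterification of the primary hydroxyl of F1 with F2 (EDC, DMAP, CH2Cl2; the chelated phenol stays free) would give the phenacyl ester F3. Base (K2CO3, Bu4NBr, toluene, 80 °C) would then induce a Baker–Venkataraman-type aroyl shift to the 2-hydroxy-1,3-diketone F4, whose cyclodehydration through the free phenol gives 18.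

Step 2. At the temperature needed the prenyl group may be lost as isoprene, and the newly formed ortho-(1,1-dimethylallyl)phenol may rearrange further (abnormal Claisen) or cyclise onto its alkene. The fallback traps the product as an ester as it forms; it sets out from ether 3 and returns at triol 5. Ether 3 would be acetylated (Ac2O, pyridine, DMAP) to the diacetate F5 and heated in PhNEt2 with Ac2O at 180 °C. The [3,3] shift through the dienone F6 would give the rearranged phenol F7, which is acetylated at once to the triacetate F8 and so cannot react further. Methanolysis (K2CO3, MeOH, rt, Ar) would then release 5.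

Step 12. Before the last acetal has gone, acid may add methanol across or open the electron-rich chromene, or drive O7 onto the 1,1-dimethylallyl alkene. The fallback inverts the order of deprotection and ring closure so that the chromene never meets acid; it sets out from flavonol 18 and returns at target 23. The same methanolic HCl would cleave the three acetals of 18 to the tetrahydroxy propargyl ether F9. Heating F9 (degassed DMF, 130 °C, Ar) would run the same cascade through the allenyl dienone F10, the allenyl catechol F11 and the ortho-quinone methide F12 to give 23 directly.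

Further compounds
F1 | step 10 | 2-hydroxy-1-[2-hydroxy-4,6-bis(methoxymethoxy)-3-(2-methylbut-3-en-2-yl)phenyl]ethanone | OCC(=O)c1c(OCOC)cc(OCOC)c(C(C)(C)C=C)c1O
F2 | step 10 | 5-(methoxymethoxy)-4-[(2-methylbut-3-yn-2-yl)oxy]-2-(3-methylbut-2-en-1-yl)benzoic acid | OC(=O)c1cc(OCOC)c(OC(C)(C)C#C)cc1CC=C(C)C
F3 | step 10 | 2-[2-hydroxy-4,6-bis(methoxymethoxy)-3-(2-methylbut-3-en-2-yl)phenyl]-2-oxoethyl 5-(methoxymethoxy)-4-[(2-methylbut-3-yn-2-yl)oxy]-2-(3-methylbut-2-en-1-yl)benzoate | C=CC(C)(C)c1c(O)c(C(=O)COC(=O)c2cc(OCOC)c(OC(C)(C)C#C)cc2CC=C(C)C)c(OCOC)cc1OCOC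
F4 | step 10 | 2-hydroxy-1-[2-hydroxy-4,6-bis(methoxymethoxy)-3-(2-methylbut-3-en-2-yl)phenyl]-3-[5-(methoxymethoxy)-4-(2-methylbut-3-yn-2-yloxy)-2-(3-methylbut-2-en-1-yl)phenyl]propane-1,3-dione (racemic, not isolated) | C=CC(C)(C)c1c(O)c(C(=O)C(O)C(=O)c2cc(OCOC)c(OC(C)(C)C#C)cc2CC=C(C)C)c(OCOC)cc1OCOC
F5 | step 2 | 2-acetyl-5-(3-methylbut-2-en-1-yloxy)-1,3-phenylene diacetate | CC(=O)Oc1cc(OCC=C(C)C)cc(OC(C)=O)c1C(C)=O
F6 | step 2 | 4-acetyl-3,5-diacetoxy-6-(2-methylbut-3-en-2-yl)cyclohexa-2,4-dien-1-one (racemic, not isolated) | CC(=O)OC1=CC(=O)C(C(C)(C)C=C)C(OC(C)=O)=C1C(C)=O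
F7 | step 2 | 2-acetyl-5-hydroxy-4-(2-methylbut-3-en-2-yl)-1,3-phenylene diacetate (not isolated) | CC(=O)Oc1cc(O)c(C(C)(C)C=C)c(OC(C)=O)c1C(C)=O
F8 | step 2 | 2-acetyl-4-(2-methylbut-3-en-2-yl)benzene-1,3,5-triyl triacetate | CC(=O)Oc1cc(OC(C)=O)c(C(C)(C)C=C)c(OC(C)=O)c1C(C)=O
F9 | step 12 | 3,5,7-trihydroxy-2-[5-hydroxy-4-(2-methylbut-3-yn-2-yloxy)-2-(3-methylbut-2-en-1-yl)phenyl]-8-(2-methylbut-3-en-2-yl)-4H-chromen-4-one | C=CC(C)(C)c1c(O)cc(O)c2c(=O)c(O)c(-c3cc(O)c(OC(C)(C)C#C)cc3CC=C(C)C)oc12
F10 | step 12 | unprotected allenyl dienone, ring B as 3-hydroxy-5-(3-methylbuta-1,2-dienyl)-6-(3-methylbut-2-en-1-yl)-4-oxocyclohexa-2,6-dien-1-yl (racemic, not isolated) | C=CC(C)(C)c1c(O)cc(O)c2c(=O)c(O)c(C3=C(CC=C(C)C)C(C=C=C(C)C)C(=O)C(O)=C3)oc12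
F11 | step 12 | 2-[4,5-dihydroxy-3-(3-methylbuta-1,2-dienyl)-2-(3-methylbut-2-en-1-yl)phenyl]-3,5,7-trihydroxy-8-(2-methylbut-3-en-2-yl)-4H-chromen-4-one (not isolated) | C=CC(C)(C)c1c(O)cc(O)c2c(=O)c(O)c(-c3cc(O)c(O)c(C=C=C(C)C)c3CC=C(C)C)oc12
F12 | step 12 | unprotected ortho-quinone methide, ring B as 5'-hydroxy-4'-oxo-3'-(3-methylbut-2-enylidene)cyclohexadiene bearing the 2'-prenyl group (not isolated) | C=CC(C)(C)c1c(O)cc(O)c2c(=O)c(O)c(C3=C(CC=C(C)C)C(=CC=C(C)C)C(=O)C(O)=C3)oc12
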